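**Strategy.** The route rests on reading the two cis methyl groups on the adjacent quaternary carbons C1 and C2 of the cyclopentane as the two CH2 groups of a thiolane fused across the C1–C2 bond, and the two carbonyl-bearing arms as the carbonyls of an anhydride on the same bond. One (3+2) cycloaddition of the parent thiocarbonyl ylide to the tetrasubstituted alkene of the flat, doubly activated bicycle 1-cyclopentene-1,2-dicarboxylic anhydride forms both quaternary centres and both future C–CH3 bonds, necessarily cis, as a meso propellane. Desulfurisation, alkaloid-mediated opening of the resulting meso anhydride, homologation of the acid and late oxidations complete the synthesis.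

Key step: step 1

Assumption: the alkaloid is taken to direct methanol, as with other cis-fused bicyclic meso anhydrides, onto the methyl-bearing face; in step 3 whichever of quinidine and quinine delivers the (1S,2R) hemiester 6 is used.

**Step 1**
Reactants: 1 1-cyclopentene-1,2-dicarboxylic anhydride; 2 chloromethyl (trimethylsilyl)methyl sulfide
Product: 4 meso-3-oxa-7-thia[3.3.3]propellane-2,4-dione, via thioformaldehyde S-methylide 3 (not isolated)
Conditions: CsF (dried, 3 equiv), MeCN, rt → 40 °C, 2 (3 equiv) added slowly by syringe pump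
Reagents that add atoms: none
Why: Fluoride attacks silicon of 2 and the resulting α-thio carbanion expels chloride, releasing the parent thiocarbonyl ylide 3, an electron-rich dipole that should add in a concerted, suprafacial [π4s+π2s] manner to the low-LUMO alkene of 1. The closest known reaction type is the thiocarbonyl ylide (3+2) cycloaddition to maleic anhydride, maleimides and fumarates, which has been extended to tetrasubstituted acceptors before reductive desulfurisation. The thiolane ring is closed by the cycloaddition itself, both C–CH2 bonds forming on the same face of the alkene in one transition state, so no separate cyclisation is involved. The two new quaternary stereocentres are set by that suprafacial delivery and by the ring fusion, since only the cis-fused propellane can exist, and because the product is meso no facial selectivity is required. The step does need the dipole to take the hindered C=C in preference to the anhydride C=O groups and to its own oligomerisation; the anhydride ring holds both carbonyls coplanar with the alkene and ties the substituents back, and slow addition of 2 keeps the ylide concentration low.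

**Step 2**
Reactants: 4 meso-3-oxa-7-thia[3.3.3]propellane-2,4-dione
Product: 5 meso-cis-1,2-dimethylcyclopentane-1,2-dicarboxylic anhydride
Conditions: Raney Ni (W-2, washed neutral, solvent-exchanged to dry THF), THF, 50 °C; filtration, toluene azeotrope
Reagents that add atoms: none
Why: Raney-nickel desulfurisation (hydrogenolysis of both C–S bonds) should turn the CH2–S–CH2 bridge into the two methyl groups while the anhydride, which is not reducible under these conditions and recloses readily if opened by traces of water, is kept; the quaternary centres are not touched, so the methyls stay cis.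

**Step 3**
Reactants: 5 meso-cis-1,2-dimethylcyclopentane-1,2-dicarboxylic anhydride
Product: 6 (1S,2R)-2-(methoxycarbonyl)-1,2-dimethylcyclopentane-1-carboxylic acid
Conditions: quinidine or quinine (1.1 equiv, the alkaloid giving (1S,2R)-6), MeOH (5 equiv), toluene, −20 °C; cold aq. HCl work-up (alkaloid recovered), product used promptly
Reagents that add atoms: methanol, CO
Why: Cinchona-alkaloid-mediated desymmetrising alcoholysis of a cyclic meso anhydride: the alkaloid acts as a chiral general base that delivers methanol to one of the two enantiotopic carbonyls over the convex, methyl-bearing face, which fixes the absolute configuration of both quaternary carbons, and the opening is placed after desulfurisation because the two faces of 5 (two free methyls against the folded trimethylene bridge) differ more than the thiolane and cyclopentane faces of 4.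

**Step 4**
Reactants: 6 (1S,2R)-2-(methoxycarbonyl)-1,2-dimethylcyclopentane-1-carboxylic acid
Product: 8 methyl (1R,2S)-2-(diazoacetyl)-1,2-dimethylcyclopentane-1-carboxylate, via acid chloride 7 (not isolated)
Conditions: (COCl)2, DMF (cat.), CH2Cl2, 0 °C; evaporate cold; CH2N2 (excess), Et2O, 0 °C
Reagents that add atoms: diazomethane, C=[N+]=[N-]
Why: First half of the Arndt–Eistert homologation: the acid is converted into its chloride and acylates diazomethane (a second equivalent scavenges HCl), the chloride being kept cold and used at once so that exchange with the neighbouring ester, which would racemise the material, does not compete.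

**Step 5**
Reactants: 8 methyl (1R,2S)-2-(diazoacetyl)-1,2-dimethylcyclopentane-1-carboxylate
Product: 10 methyl (1R,2R)-2-{2-[methoxy(methyl)amino]-2-oxoethyl}-1,2-dimethylcyclopentane-1-carboxylate, via ketene 9 (not isolated)
Conditions: hν (365 nm), MeNH(OMe)·HCl, Et3N, THF, rt
Reagents that add atoms: N,O-dimethylhydroxylamine (as hydrochloride), CNOC
Why: Photochemical Wolff rearrangement: loss of N2 with 1,2-shift of the ring carbon, which migrates with retention, gives ketene 9 and the amine traps it as the Weinreb amide; irradiation is preferred to silver catalysis because α-quaternary diazoketones often resist the latter.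

**Step 6**
Reactants: 10 methyl (1R,2R)-2-{2-[methoxy(methyl)amino]-2-oxoethyl}-1,2-dimethylcyclopentane-1-carboxylate
Product: 11 methyl (1R,2R)-1,2-dimethyl-2-(2-oxoethyl)cyclopentane-1-carboxylate
Conditions: DIBAL-H (1.2 equiv), THF, −78 °C; aq. Rochelle salt
Reagents that add atoms: none
Why: Weinreb amide reduction: DIBAL-H gives a chelated tetrahedral adduct that collapses to the aldehyde only on work-up, while the ester, buried between two quaternary carbons, should not react at −78 °C with a near-stoichiometric charge.

**Step 7**
Reactants: 11 methyl (1R,2R)-1,2-dimethyl-2-(2-oxoethyl)cyclopentane-1-carboxylate; 12 propargyl bromide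
Product: 14 methyl (1R,2R)-2-(2-hydroxypent-4-yn-1-yl)-1,2-dimethylcyclopentane-1-carboxylate (carbinol epimers), via allenylzinc bromide 13 (not isolated)
Conditions: Zn dust, THF/sat. aq. NH4Cl, 0 °C → rt
Reagents that add atoms: none
Why: Barbier propargylation: the allenylzinc species formed in situ adds to the aldehyde through an SE2′ transition state to give the homopropargylic alcohol, the mild aqueous medium sparing the hindered ester; the carbinol centre forms without control, which does not matter because it becomes a ketone in the last step.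

**Step 8**
Reactants: 14 methyl (1R,2R)-2-(2-hydroxypent-4-yn-1-yl)-1,2-dimethylcyclopentane-1-carboxylate
Product: 15 methyl (1R,2R)-2-[2-(tert-butyldimethylsilyloxy)pent-4-yn-1-yl]-1,2-dimethylcyclopentane-1-carboxylate
Conditions: TBSCl, imidazole, DMF, rt
Reagents that add atoms: tert-butyldimethylsilyl chloride, CC(C)(C)[Si](C)(C)Cl
Why: Standard silylation of a secondary alcohol, which also blocks lactonisation onto the C1 ester and protects the carbinol during the organometallic and oxidation steps that follow.

**Step 9**
Reactants: 16 2-hydroxy-3-methylbenzaldehyde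
Product: 17 2-(tert-butyldimethylsilyloxy)-3-methylbenzaldehyde
Conditions: TBSCl, imidazole, DMF, rt
Reagents that add atoms: tert-butyldimethylsilyl chloride, CC(C)(C)[Si](C)(C)Cl
Why: Imidazole-promoted silylation masks the acidic phenol for the reduction, halide formation and cross-coupling.

**Step 10**
Reactants: 17 2-(tert-butyldimethylsilyloxy)-3-methylbenzaldehyde
Product: 18 [2-(tert-butyldimethylsilyloxy)-3-methylphenyl]methanol
Conditions: NaBH4, MeOH, 0 °C
Reagents that add atoms: none
Why: Borohydride reduction of an aromatic aldehyde in a protic solvent at 0 °C, where the aryl silyl ether should neither be cleaved nor migrate.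

**Step 11**
Reactants: 18 [2-(tert-butyldimethylsilyloxy)-3-methylphenyl]methanol
Product: 20 tert-butyl[2-(chloromethyl)-6-methylphenoxy]dimethylsilane, via benzylic mesylate 19 (not isolated)
Conditions: MsCl, Et3N, CH2Cl2, 0 °C; then LiCl, DMF, rt
Reagents that add atoms: lithium chloride, [Li+].[Cl-]
Why: Mesylation of the benzylic alcohol followed by SN2 displacement with chloride, a neutral-to-basic sequence that spares the aryl silyl ether.

**Step 12**
Reactants: 15 methyl (1R,2R)-2-[2-(tert-butyldimethylsilyloxy)pent-4-yn-1-yl]-1,2-dimethylcyclopentane-1-carboxylate; 20 tert-butyl[2-(chloromethyl)-6-methylphenoxy]dimethylsilane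
Product: 22 methyl (1R,2R)-2-[(4E)-2-(tert-butyldimethylsilyloxy)-6-{2-(tert-butyldimethylsilyloxy)-3-methylphenyl}-4-methylhex-4-en-1-yl]-1,2-dimethylcyclopentane-1-carboxylate, via alkenyldimethylalane 21 (not isolated)
Conditions: Me3Al (3 equiv), Cp2ZrCl2 (0.3 equiv), CH2Cl2, 0 °C → rt; volatiles removed in vacuo; then 20, Pd(PPh3)4 (5 mol %), THF, rt
Reagents that add atoms: trimethylaluminium, C[Al](C)C
Why: Negishi zirconium-catalysed carboalumination adds methyl and aluminium syn across the terminal alkyne with aluminium on the terminal carbon, and palladium-catalysed cross-coupling of the alkenylalane with the benzylic chloride proceeds with retention, so the trisubstituted alkene is formed as the E isomer; excess Me3Al is stripped first so that it cannot methylate the benzylic chloride.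

**Step 13**
Reactants: 22 methyl (1R,2R)-2-[(4E)-2-(tert-butyldimethylsilyloxy)-6-{2-(tert-butyldimethylsilyloxy)-3-methylphenyl}-4-methylhex-4-en-1-yl]-1,2-dimethylcyclopentane-1-carboxylate
Product: 23 [(1R,2R)-2-[(4E)-2-(tert-butyldimethylsilyloxy)-6-{2-(tert-butyldimethylsilyloxy)-3-methylphenyl}-4-methylhex-4-en-1-yl]-1,2-dimethylcyclopentyl]methanol
Conditions: DIBAL-H (3 equiv), CH2Cl2, −78 → 0 °C; aq. Rochelle salt
Reagents that add atoms: none
Why: Hydride reduction of the ester to the primary alcohol, for which an excess of DIBAL-H at 0 °C should overcome the steric shielding while silyl ethers and the alkene are inert.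

**Step 14**
Reactants: 23 [(1R,2R)-2-[(4E)-2-(tert-butyldimethylsilyloxy)-6-{2-(tert-butyldimethylsilyloxy)-3-methylphenyl}-4-methylhex-4-en-1-yl]-1,2-dimethylcyclopentyl]methanol
Product: 24 (1R,2R)-2-[(4E)-2-(tert-butyldimethylsilyloxy)-6-{2-(tert-butyldimethylsilyloxy)-3-methylphenyl}-4-methylhex-4-en-1-yl]-1,2-dimethylcyclopentane-1-carbaldehyde
Conditions: Dess–Martin periodinane, NaHCO3, CH2Cl2, rt
Reagents that add atoms: none
Why: Dess–Martin oxidation of the neopentyl primary alcohol to a non-enolisable aldehyde under buffered, neutral conditions that leave both silyl ethers and the alkene alone.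

**Step 15**
Reactants: 24 (1R,2R)-2-[(4E)-2-(tert-butyldimethylsilyloxy)-6-{2-(tert-butyldimethylsilyloxy)-3-methylphenyl}-4-methylhex-4-en-1-yl]-1,2-dimethylcyclopentane-1-carbaldehyde; 25 prenyl chloride (1-chloro-3-methylbut-2-ene)
Product: 27 1-[(1R,2R)-2-[(4E)-2-(tert-butyldimethylsilyloxy)-6-{2-(tert-butyldimethylsilyloxy)-3-methylphenyl}-4-methylhex-4-en-1-yl]-1,2-dimethylcyclopentyl]-4-methylpent-3-en-1-ol (carbinol epimers), via prenylbarium chloride 26 (not isolated)
Conditions: active Ba (BaI2, 2 equiv lithium biphenylide, THF, rt); 25, −78 °C; then 24, −78 °C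
Reagents that add atoms: none
Why: Allylbarium addition: prenylbarium reagents attack aldehydes through their unsubstituted α-carbon at −78 °C, giving the linear 3-methylbut-2-enyl carbinol, and the neopentyl environment of the aldehyde further disfavours γ-attack, which would place a quaternary carbon next to the carbinol; the new carbinol centre is uncontrolled and is oxidised later.

**Step 16**
Reactants: 27 1-[(1R,2R)-2-[(4E)-2-(tert-butyldimethylsilyloxy)-6-{2-(tert-butyldimethylsilyloxy)-3-methylphenyl}-4-methylhex-4-en-1-yl]-1,2-dimethylcyclopentyl]-4-methylpent-3-en-1-ol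
Product: 28 2-[(2E)-5-hydroxy-6-{(1R,2R)-2-(1-hydroxy-4-methylpent-3-en-1-yl)-1,2-dimethylcyclopentyl}-3-methylhex-2-en-1-yl]-6-methylphenol
Conditions: TBAF (3 equiv), THF, 0 °C → rt
Reagents that add atoms: none
Why: Fluoride-induced cleavage of the Si–O bonds removes the aryl and the secondary alkyl silyl ethers in one operation.

**Step 17**
Reactants: 28 2-[(2E)-5-hydroxy-6-{(1R,2R)-2-(1-hydroxy-4-methylpent-3-en-1-yl)-1,2-dimethylcyclopentyl}-3-methylhex-2-en-1-yl]-6-methylphenol
Product: 29 2-[(2E)-5-hydroxy-6-{(1R,2R)-2-(1-hydroxy-4-methylpent-3-en-1-yl)-1,2-dimethylcyclopentyl}-3-methylhex-2-en-1-yl]-6-methylcyclohexa-2,5-diene-1,4-dione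
Conditions: Fremy's salt (2.5 equiv), KH2PO4, H2O/acetone, rt
Reagents that add atoms: potassium nitrosodisulfonate (Fremy's salt), [K+].[K+].[O]N(S(=O)(=O)[O-])S(=O)(=O)[O-]
Why: Teuber oxidation: Fremy's radical abstracts the phenolic hydrogen and a second equivalent adds at the free para position of the 2,6-dialkylphenol, giving the p-benzoquinone after loss of imidodisulfonate, without touching the secondary alcohols or the alkenes.

**Step 18**
Reactants: 29 2-[(2E)-5-hydroxy-6-{(1R,2R)-2-(1-hydroxy-4-methylpent-3-en-1-yl)-1,2-dimethylcyclopentyl}-3-methylhex-2-en-1-yl]-6-methylcyclohexa-2,5-diene-1,4-dione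
Product: 30 the target, 2-[(2E)-6-{(1R,2R)-1,2-dimethyl-2-(4-methylpent-3-enoyl)cyclopentyl}-3-methyl-5-oxohex-2-en-1-yl]-6-methylcyclohexa-2,5-diene-1,4-dione
Conditions: Dess–Martin periodinane (3 equiv), NaHCO3, CH2Cl2, 0 °C → rt
Reagents that add atoms: none
Why: Dess–Martin oxidation of both homoallylic secondary alcohols under bicarbonate buffer gives the two β,γ-unsaturated ketones at the very end, so that the double bonds have no opportunity to move into conjugation, and the quinone is inert to the reagent.

**Compound list**

1 | 1-cyclopentene-1,2-dicarboxylic anhydride | O=C1OC(=O)C2=C1CCC2 | starting material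
2 | chloromethyl (trimethylsilyl)methyl sulfide | C[Si](C)(C)CSCCl | starting material
3 | thioformaldehyde S-methylide (parent thiocarbonyl ylide) | [CH2-][S+]=C | intermediate (not isolated)
4 | meso-3-oxa-7-thia[3.3.3]propellane-2,4-dione (thiolane, cyclopentane and anhydride rings sharing the bond between the two quaternary carbons) | O=C1OC(=O)[C@@]23CCC[C@@]12CSC3 | intermediate
5 | meso-cis-1,2-dimethylcyclopentane-1,2-dicarboxylic anhydride | O=C1OC(=O)[C@@]2(C)CCC[C@@]12C | intermediate
6 | (1S,2R)-2-(methoxycarbonyl)-1,2-dimethylcyclopentane-1-carboxylic acid | COC(=O)[C@]1(C)CCC[C@]1(C)C(=O)O | intermediate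
7 | methyl (1R,2S)-2-(chlorocarbonyl)-1,2-dimethylcyclopentane-1-carboxylate | COC(=O)[C@]1(C)CCC[C@]1(C)C(Cl)=O | intermediate (not isolated)
8 | methyl (1R,2S)-2-(diazoacetyl)-1,2-dimethylcyclopentane-1-carboxylate | COC(=O)[C@]1(C)CCC[C@]1(C)C(=O)C=[N+]=[N-] | intermediate
9 | methyl (1R,2R)-1,2-dimethyl-2-(2-oxoethenyl)cyclopentane-1-carboxylate (ketene) | COC(=O)[C@]1(C)CCC[C@]1(C)C=C=O | intermediate (not isolated)
10 | methyl (1R,2R)-2-{2-[methoxy(methyl)amino]-2-oxoethyl}-1,2-dimethylcyclopentane-1-carboxylate | COC(=O)[C@]1(C)CCC[C@]1(C)CC(=O)N(C)OC | intermediate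
11 | methyl (1R,2R)-1,2-dimethyl-2-(2-oxoethyl)cyclopentane-1-carboxylate | COC(=O)[C@]1(C)CCC[C@]1(C)CC=O | intermediate
12 | propargyl bromide | C#CCBr | starting material
13 | allenylzinc bromide | C=C=C[Zn]Br | intermediate (not isolated)
14 | methyl (1R,2R)-2-(2-hydroxypent-4-yn-1-yl)-1,2-dimethylcyclopentane-1-carboxylate (carbinol epimers) | COC(=O)[C@]1(C)CCC[C@]1(C)CC(O)CC#C | intermediate
15 | methyl (1R,2R)-2-[2-(tert-butyldimethylsilyloxy)pent-4-yn-1-yl]-1,2-dimethylcyclopentane-1-carboxylate (epimers at the silyloxy carbon) | COC(=O)[C@]1(C)CCC[C@]1(C)CC(O[Si](C)(C)C(C)(C)C)CC#C | intermediate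
16 | 2-hydroxy-3-methylbenzaldehyde | Cc1cccc(C=O)c1O | starting material
17 | 2-(tert-butyldimethylsilyloxy)-3-methylbenzaldehyde | Cc1cccc(C=O)c1O[Si](C)(C)C(C)(C)C | intermediate
18 | [2-(tert-butyldimethylsilyloxy)-3-methylphenyl]methanol | Cc1cccc(CO)c1O[Si](C)(C)C(C)(C)C | intermediate
19 | 2-(tert-butyldimethylsilyloxy)-3-methylbenzyl methanesulfonate | Cc1cccc(COS(C)(=O)=O)c1O[Si](C)(C)C(C)(C)C | intermediate (not isolated)
20 | tert-butyl[2-(chloromethyl)-6-methylphenoxy]dimethylsilane | Cc1cccc(CCl)c1O[Si](C)(C)C(C)(C)C | intermediate
21 | (E)-alkenyldimethylalane from 15 (Me on the internal and AlMe2 on the terminal alkene carbon, chain and Al trans) | COC(=O)[C@]1(C)CCC[C@]1(C)CC(O[Si](C)(C)C(C)(C)C)C/C(C)=C/[Al](C)C | intermediate (not isolated)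
22 | methyl (1R,2R)-2-[(4E)-2-(tert-butyldimethylsilyloxy)-6-{2-(tert-butyldimethylsilyloxy)-3-methylphenyl}-4-methylhex-4-en-1-yl]-1,2-dimethylcyclopentane-1-carboxylate | COC(=O)[C@]1(C)CCC[C@]1(C)CC(O[Si](C)(C)C(C)(C)C)C/C(C)=C/Cc1cccc(C)c1O[Si](C)(C)C(C)(C)C | intermediate
23 | primary alcohol from 22 (CH2OH on C1 in place of CO2Me) | OC[C@]1(C)CCC[C@]1(C)CC(O[Si](C)(C)C(C)(C)C)C/C(C)=C/Cc1cccc(C)c1O[Si](C)(C)C(C)(C)C | intermediate
24 | aldehyde from 23 (CHO on C1) | O=C[C@]1(C)CCC[C@]1(C)CC(O[Si](C)(C)C(C)(C)C)C/C(C)=C/Cc1cccc(C)c1O[Si](C)(C)C(C)(C)C | intermediate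
25 | prenyl chloride (1-chloro-3-methylbut-2-ene) | CC(C)=CCCl | starting material
26 | prenylbarium chloride | CC(C)=CC[Ba]Cl | intermediate (not isolated)
27 | bis-silyl homoallylic alcohol (C1 carries CH(OH)CH2CH=CMe2; carbinol epimers) | CC(C)=CCC(O)[C@]1(C)CCC[C@]1(C)CC(O[Si](C)(C)C(C)(C)C)C/C(C)=C/Cc1cccc(C)c1O[Si](C)(C)C(C)(C)C | intermediate
28 | 2-[(2E)-5-hydroxy-6-{(1R,2R)-2-(1-hydroxy-4-methylpent-3-en-1-yl)-1,2-dimethylcyclopentyl}-3-methylhex-2-en-1-yl]-6-methylphenol | CC(C)=CCC(O)[C@]1(C)CCC[C@]1(C)CC(O)C/C(C)=C/Cc1cccc(C)c1O | intermediate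
29 | quinone diol: 2-[(2E)-5-hydroxy-6-{(1R,2R)-2-(1-hydroxy-4-methylpent-3-en-1-yl)-1,2-dimethylcyclopentyl}-3-methylhex-2-en-1-yl]-6-methylcyclohexa-2,5-diene-1,4-dione | CC(C)=CCC(O)[C@]1(C)CCC[C@]1(C)CC(O)C/C(C)=C/CC1=CC(=O)C=C(C)C1=O | intermediate
30 | 2-[(2E)-6-{(1R,2R)-1,2-dimethyl-2-(4-methylpent-3-enoyl)cyclopentyl}-3-methyl-5-oxohex-2-en-1-yl]-6-methylcyclohexa-2,5-diene-1,4-dione | CC(C)=CCC(=O)[C@]1(C)CCC[C@]1(C)CC(=O)C/C(C)=C/CC1=CC(=O)C=C(C)C1=O | target

**Step count.** 18 steps in total. The longest linear sequence is 15 steps (steps 1–8 and 12–18); the arene arm (steps 9–11) is 3 steps.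

**Steps most likely to fail**

1. Step 1. The short-lived ylide may dimerise or polymerise faster than it adds to the tetrasubstituted, sterically shielded alkene, and fluoride may reversibly open the anhydride and lower its reactivity. The fallback sets out from 1 and rejoins the route at 5, using the same alkene as a dienophile instead of a dipolarophile. Thermal Diels–Alder reaction of 1 with buta-1,3-diene (sealed tube, about 160 °C, hydroquinone) should give the meso 8-oxa[4.3.3]propell-3-ene-7,9-dione F1. Ozonolysis (O3, CH2Cl2, −78 °C; PPh3) should open its cyclohexene ring to meso-cis-1,2-bis(2-oxoethyl)cyclopentane-1,2-dicarboxylic anhydride F2. Twofold Tsuji–Wilkinson decarbonylation (RhCl(PPh3)3, 2 equiv, toluene, reflux) should then shorten each CH2CHO arm to a methyl group, giving 5.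

2. Step 3. The alkaloid may not distinguish the two enantiotopic carbonyls well enough, because each is flanked on one face by a methyl group and on the other by a ring CH2 of similar size, and the hindered anhydride may react only at temperatures where selectivity falls. The fallback sets out from 5 and rejoins the route at 6, replacing asymmetric induction by resolution. Opening of 5 without selectivity (NaOMe, MeOH, 0 °C) should give 6 together with its antipode, (1R,2S)-2-(methoxycarbonyl)-1,2-dimethylcyclopentane-1-carboxylic acid F3. Fractional crystallisation with 1-phenylethylamine of the appropriate handedness is expected to deposit the 1-phenylethylammonium salt of 6 F4, and acidification (aq. HCl, EtOAc) of the purified salt returns 6.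

3. Step 12. Transfer of the alkenyl group from aluminium to palladium may be slow, and residual aluminium species may ionise or methylate the electron-rich benzylic chloride. The fallback sets out from 15 (through alane 21) and rejoins the route at 22, separating the two events. The alane 21 is quenched with iodine (THF, −30 °C) to give the isolable (E)-alkenyl iodide F5. Separately, 20 is converted with zinc dust and LiCl in THF into 2-(tert-butyldimethylsilyloxy)-3-methylbenzylzinc chloride F6. Negishi cross-coupling of F5 with F6 (Pd(OAc)2, SPhos, THF, rt) should then give 22.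

**Further compounds**

F1 | step 1 | meso-8-oxa[4.3.3]propell-3-ene-7,9-dione (Diels–Alder adduct of 1 with buta-1,3-diene) | O=C1OC(=O)[C@@]23CCC[C@@]12CC=CC3
F2 | step 1 | meso-cis-1,2-bis(2-oxoethyl)cyclopentane-1,2-dicarboxylic anhydride | O=C1OC(=O)[C@@]2(CC=O)CCC[C@@]12CC=O
F3 | step 3 | (1R,2S)-2-(methoxycarbonyl)-1,2-dimethylcyclopentane-1-carboxylic acid (antipode of 6) | COC(=O)[C@@]1(C)CCC[C@@]1(C)C(=O)O
F4 | step 3 | 1-phenylethylammonium (1S,2R)-2-(methoxycarbonyl)-1,2-dimethylcyclopentane-1-carboxylate (one enantiomer of the amine, drawn without its configuration) | COC(=O)[C@]1(C)CCC[C@]1(C)C(=O)[O-].CC([NH3+])c1ccccc1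
F5 | step 12 | methyl (1R,2R)-2-[(4E)-2-(tert-butyldimethylsilyloxy)-5-iodo-4-methylpent-4-en-1-yl]-1,2-dimethylcyclopentane-1-carboxylate | COC(=O)[C@]1(C)CCC[C@]1(C)CC(O[Si](C)(C)C(C)(C)C)C/C(C)=C/I
F6 | step 12 | 2-(tert-butyldimethylsilyloxy)-3-methylbenzylzinc chloride | Cc1cccc(C[Zn]Cl)c1O[Si](C)(C)C(C)(C)C
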